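**Retrosynthetic overview**
1. C2–O bond (last step, sets C2): face-selective oxygen transfer from an N-sulfonyloxaziridine to the Z-enolate of deoxy ketone 5, held in a chiral spiroborate that the ketone's own 2-OH/C=O pair forms with a C2-symmetric diol; the work-up also frees the 4-OH.
2. C2–C3 bond: C-alkylation of the O,C-dianion of the 4-O-silylated acetophenone 2 with (2E,6E)-farnesyl bromide 3, which brings all three alkenes with their geometry.
3. 2 comes from 2,4-dihydroxyacetophenone 1 by selective silylation of the 4-OH.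
4. Rings: none is built; the benzene ring is bought, and the only ring formed is the transient six-membered boron chelate of the last step.

Assumption: bromide 3, diol 6 and the racemic Davis oxaziridine are bought; the axis of the binaphthyl unit is not shown because SMILES has no symbol for it.

**Step 1**
Reactants: 1 2,4-dihydroxyacetophenone
Product: 2 1-[4-(tert-butyldimethylsilyloxy)-2-hydroxyphenyl]ethan-1-one
Conditions: TBSCl (1.05 equiv), imidazole (2 equiv), CH2Cl2, 0 °C to rt
Reagents that add atoms: tert-butyldimethylsilyl chloride, CC(C)(C)[Si](C)(C)Cl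
Why: Selective O-silylation; the 2-OH is hydrogen-bonded to the ketone and hindered, so only the 4-OH reacts, and no stereocentre is involved.

**Step 2**
Reactants: 2 1-[4-(tert-butyldimethylsilyloxy)-2-hydroxyphenyl]ethan-1-one; 3 (2E,6E)-farnesyl bromide
Product: 5 (4E,8E)-1-[4-(tert-butyldimethylsilyloxy)-2-hydroxyphenyl]-5,9,13-trimethyltetradeca-4,8,12-trien-1-one, via dilithium phenoxide enolate 4 (not isolated)
Conditions: LiN(i-Pr)2 (2.2 equiv, bought as solution), THF, −78 to −20 °C; then 3 (0.85 equiv), −78 to −20 °C; AcOH quench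
Reagents that add atoms: none
Why: Enolate C-alkylation (SN2 at the primary allylic bromide) of the O,C-dianion, in which the chelated lithium phenoxide is far less nucleophilic than the enolate carbon; the bromide is limiting to suppress a second alkylation, and the E alkenes are carried through unchanged.

**Step 3**
Reactants: 5 (4E,8E)-1-[4-(tert-butyldimethylsilyloxy)-2-hydroxyphenyl]-5,9,13-trimethyltetradeca-4,8,12-trien-1-one; 6 3,3'-bis[3,5-bis(trifluoromethyl)phenyl]-1,1'-bi-2-naphthol, as the single enantiomer that delivers (2R)-10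
Product: 10 (2R,4E,8E)-1-(2,4-dihydroxyphenyl)-2-hydroxy-5,9,13-trimethyltetradeca-4,8,12-trien-1-one, via spiroborate chelate 7 (not isolated), via potassium spiroborate enolate 8 (not isolated), via hydroxylated spiroborate chelate 9 (not isolated)
Conditions: 6 (1.05 equiv), B(OMe)3 (1.05 equiv), toluene, 50 °C, then evaporate to dryness; KN(SiMe3)2 (1.05 equiv), THF, −78 °C; (±)-trans-3-phenyl-2-(phenylsulfonyl)oxaziridine (1.3 equiv), −78 to −40 °C; AcOH; KHF2 (6 equiv), MeOH–H2O, rt
Reagents that add atoms: trans-3-phenyl-2-(phenylsulfonyl)oxaziridine, O=S(=O)(c1ccccc1)N1OC1c1ccccc1 (the hydroxyl O of 9 and 10); trimethyl borate, COB(OC)OC (the boron of 7, 8 and 9 only)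
Why: Proposed new method: enantioselective enolate hydroxylation inside a chiral spiroborate that the substrate's own 2-OH/C=O pair builds with a C2-symmetric diol. The phenol O and ketone O clamp the diolate–boron unit into the neutral tetrahedral chelate 7 (the BF2 chelates of 2-acylphenols are the known parallel), which acidifies the α-CH2 and locks arene, C=O and the future enolate in one plane. KN(SiMe3)2 then gives only the Z enolate 8, because the E isomer would push C3 into the coplanar arene H-6. In a quadrant model of the tetrahedral spiro centre, one 3-aryl arm of the required diolate enantiomer lies over the Si face of C2, so C2 attacks the oxaziridine oxygen (SN2 at O) from the open Re face and sets (R). The product stays on boron as an alkoxide, which is not enolised again, so it neither racemises nor over-oxidises, and isolated trisubstituted alkenes do not react with an N-sulfonyloxaziridine at these temperatures. KHF2 finally breaks the B–O bonds, returns 6 and cleaves the aryl silyl ether. Closest known reaction type: Davis oxidation of preformed ketone enolates with N-sulfonyloxaziridines, merged here with chiral-boron control of an enolate as in boron-mediated aldol chemistry.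

**Compound list**
1 | 2,4-dihydroxyacetophenone | CC(=O)c1ccc(O)cc1O | starting material
2 | 1-[4-(tert-butyldimethylsilyloxy)-2-hydroxyphenyl]ethan-1-one | CC(=O)c1ccc(O[Si](C)(C)C(C)(C)C)cc1O | intermediate
3 | (2E,6E)-farnesyl bromide, (2E,6E)-1-bromo-3,7,11-trimethyldodeca-2,6,10-triene | CC(C)=CCC/C(C)=C/CC/C(C)=C/CBr | starting material
4 | dilithium phenoxide enolate of 2 (O-2 and enolate O deprotonated; not isolated) | [Li+].[Li+].C=C([O-])c1ccc(O[Si](C)(C)C(C)(C)C)cc1[O-] | intermediate
5 | (4E,8E)-1-[4-(tert-butyldimethylsilyloxy)-2-hydroxyphenyl]-5,9,13-trimethyltetradeca-4,8,12-trien-1-one | CC(C)=CCC/C(C)=C/CC/C(C)=C/CCC(=O)c1ccc(O[Si](C)(C)C(C)(C)C)cc1O | intermediate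
6 | 3,3'-bis[3,5-bis(trifluoromethyl)phenyl]-1,1'-bi-2-naphthol (single enantiomer) | Oc1c(-c2cc(C(F)(F)F)cc(C(F)(F)F)c2)cc2ccccc2c1-c1c(O)c(-c2cc(C(F)(F)F)cc(C(F)(F)F)c2)cc2ccccc12 | starting material
7 | neutral spiroborate chelate: boron bound to both oxygens of the diolate of 6, to the phenoxide O-2 of 5 and datively to the ketone O of 5; 4-O-silyl group and (4E,8E) chain unchanged (not isolated) | CC(C)=CCC/C(C)=C/CC/C(C)=C/CCC1=[O+][B-]2(Oc3cc(O[Si](C)(C)C(C)(C)C)ccc31)Oc1c(-c3cc(C(F)(F)F)cc(C(F)(F)F)c3)cc3ccccc3c1-c1c(O2)c(-c2cc(C(F)(F)F)cc(C(F)(F)F)c2)cc2ccccc12 | intermediate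
8 | potassium salt of the Z-enolate of 7: C1=C2 double bond exocyclic to the boron chelate ring, C3 cis to the enolate O–B oxygen (not isolated) | [K+].CC(C)=CCC/C(C)=C/CC/C(C)=C/C/C=C1\O[B-]2(Oc3cc(O[Si](C)(C)C(C)(C)C)ccc31)Oc1c(-c3cc(C(F)(F)F)cc(C(F)(F)F)c3)cc3ccccc3c1-c1c(O2)c(-c2cc(C(F)(F)F)cc(C(F)(F)F)c2)cc2ccccc12 | intermediate
9 | (2R)-2-hydroxy derivative of chelate 7, after the AcOH quench (not isolated) | CC(C)=CCC/C(C)=C/CC/C(C)=C/C[C@@H](O)C1=[O+][B-]2(Oc3cc(O[Si](C)(C)C(C)(C)C)ccc31)Oc1c(-c3cc(C(F)(F)F)cc(C(F)(F)F)c3)cc3ccccc3c1-c1c(O2)c(-c2cc(C(F)(F)F)cc(C(F)(F)F)c2)cc2ccccc12 | intermediate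
10 | (2R,4E,8E)-1-(2,4-dihydroxyphenyl)-2-hydroxy-5,9,13-trimethyltetradeca-4,8,12-trien-1-one | CC(C)=CCC/C(C)=C/CC/C(C)=C/C[C@@H](O)C(=O)c1ccc(O)cc1O | target

**Step count and risks**
Total steps: 3. Longest linear sequence: 3 (1 → 2 → 5 → 10). The route has three steps, so all three are ranked, most risky first.

Step 3 (the proposed spiroborate hydroxylation). It can fail in three ways: the mixed chelate 7 may not form cleanly (ligand scrambling on boron), the borate enolate 8 may be too weak a nucleophile for the oxaziridine, or the face selectivity may be low. The sense of induction has not been tested and is to be established on the first run. The fallback is known chemistry and sets out from 5. The hydrogen-bonded 2-OH is silylated with triisopropylsilyl triflate and 2,6-lutidine in CH2Cl2 to give the bis-silyl ketone F1; the bulky silyl group is chosen so that it does not migrate to the enolate oxygen. NaN(SiMe3)2 in THF at −78 °C gives the sodium Z-enolate F2, which is oxidised with (−)-(2S,8aR)-(camphorsulfonyl)oxaziridine. This is the reagent-controlled Davis asymmetric hydroxylation, and by the propiophenone precedent this enantiomer should give the (R)-ketol; the result is the (2R)-hydroxy bis-silyl ketone F3. Bu4NF buffered with AcOH (THF, 0 °C) removes both aryl silyl ethers and the route is rejoined at 10.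

Step 2 (dianion alkylation). The risks are a second alkylation, O-allylation of the phenoxide or incomplete dianion formation. The fallback sets out from 2 and changes the nucleophile to a metalloenamine. Condensation with cyclohexylamine (toluene, Dean–Stark) gives the hydrogen-bonded N-cyclohexyl ketimine F4. LiN(i-Pr)2 (2.1 equiv) gives the dilithium phenoxide aza-enolate F5, and alkylation with 3 (Stork metalloenamine alkylation, which stops at mono-alkylation) gives the alkylated ketimine F6. Hydrolysis with aqueous AcOH/NaOAc in THF returns the route at 5.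

Step 1 (selective silylation). This is the least risky step; it could fail through bis-silyl ether formation or loss of the aryl silyl ether from the small, polar phenol on purification. The fallback sets out from 1 and leaves the protecting group out until after C–C bond formation. LiN(i-Pr)2 (3.3 equiv, THF, −78 to 0 °C) gives the trilithium trianion F7, and alkylation with 3 (AcOH quench) gives the free resorcinol ketone F8. Silylation of F8 (TBSCl, imidazole) at its only non-hydrogen-bonded OH rejoins the route at 5, bypassing 2 and step 2.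

**Further compounds**
F1 | step 3 | (4E,8E)-1-[4-(tert-butyldimethylsilyloxy)-2-(triisopropylsilyloxy)phenyl]-5,9,13-trimethyltetradeca-4,8,12-trien-1-one | CC(C)=CCC/C(C)=C/CC/C(C)=C/CCC(=O)c1ccc(O[Si](C)(C)C(C)(C)C)cc1O[Si](C(C)C)(C(C)C)C(C)C
F2 | step 3 | sodium Z-enolate of F1 (C3 cis to the enolate O) | [Na+].CC(C)=CCC/C(C)=C/CC/C(C)=C/C/C=C(\[O-])c1ccc(O[Si](C)(C)C(C)(C)C)cc1O[Si](C(C)C)(C(C)C)C(C)C
F3 | step 3 | (2R,4E,8E)-1-[4-(tert-butyldimethylsilyloxy)-2-(triisopropylsilyloxy)phenyl]-2-hydroxy-5,9,13-trimethyltetradeca-4,8,12-trien-1-one | CC(C)=CCC/C(C)=C/CC/C(C)=C/C[C@@H](O)C(=O)c1ccc(O[Si](C)(C)C(C)(C)C)cc1O[Si](C(C)C)(C(C)C)C(C)C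
F4 | step 2 | (E)-N-cyclohexyl ketimine of 2, 5-(tert-butyldimethylsilyloxy)-2-[1-(cyclohexylimino)ethyl]phenol | C/C(=N\C1CCCCC1)c1ccc(O[Si](C)(C)C(C)(C)C)cc1O
F5 | step 2 | dilithium phenoxide aza-enolate of F4 | [Li+].[Li+].C=C([N-]C1CCCCC1)c1ccc(O[Si](C)(C)C(C)(C)C)cc1[O-]
F6 | step 2 | (E)-N-cyclohexyl ketimine of 5 | CC(C)=CCC/C(C)=C/CC/C(C)=C/CC/C(=N\C1CCCCC1)c1ccc(O[Si](C)(C)C(C)(C)C)cc1O
F7 | step 1 | trilithium trianion of 1 (both phenoxides and the enolate) | [Li+].[Li+].[Li+].C=C([O-])c1ccc([O-])cc1[O-]
F8 | step 1 | (4E,8E)-1-(2,4-dihydroxyphenyl)-5,9,13-trimethyltetradeca-4,8,12-trien-1-one | CC(C)=CCC/C(C)=C/CC/C(C)=C/CCC(=O)c1ccc(O)cc1O
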